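**Plan**

1. Retrosynthesis: the free lactol is traced back to its (R)-isobutyrate and the ring A CH2OH to a CHO (racemic stictic acid level). The depsidone ester C(=O)–O bond and the diaryl ether O–C(ring A) bond are then cut, giving a ring A fluoro aldehyde ester and a ring B hydroquinone.
2. Ring B is a hexasubstituted benzene carrying in sequence O(ether), O(ester), CH3, OH and two neighbouring one-carbon groups (lactone C=O, lactol CH). It is cut at the bond between the phenol carbon and the carbon bearing the lactone carbonyl: the four heteroatom- or methyl-bearing carbons are a squarate unit, the other two an alkenyl unit.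
3. Forward, ring B first: squaric acid → 3-benzyloxy-4-methylcyclobutenedione; an alkenylmagnesium (from 3,3-diethoxypropyne via ynoate, stannylcupration, iodide) adds to its ketone carbonyl; thermolysis expands the four-membered ring to the benzene ring.
4. Ring A (from 3-fluoro-5-methylanisole by ortho-lithiation/formylation, bromination, carbonylation) is joined by SNAr (ether bond). Debenzylation and lactonisation close the seven-membered ring, and acid unmasking closes the hydroxyphthalide ring.
5. Stereochemistry: the single stereocentre (lactol carbon, R) is set by an isothiourea-catalysed acylative dynamic kinetic resolution. Aldehyde reduction and lipase alcoholysis then free the target without breaking a bond at that carbon.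
6. Benzyl replaces isopropyl on the squarate oxygen so that it is removed by hydrogenolysis; no Lewis acid then meets the methoxy aldehyde of ring A, and no strong acid meets the later benzylic alcohol.

Key step: step 7

Assumption: the lactol carbon is configurationally labile through ring–chain tautomerism, so it is set as its ester and freed last under neutral, water-free conditions; the BTM enantiomer that gives the (R)-ester is chosen by trial.

**Route**

Step 1
Reactants: 1 squaric acid
Product: 2 dibenzyl squarate
Conditions: BnOH (4 equiv), toluene, reflux, Dean–Stark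
Reagents that add atoms: benzyl alcohol, OCc1ccccc1
Why: The strongly acidic vinylogous diacid should esterify with the alcohol under azeotropic removal of water (Fischer-type esterification).

Step 2
Reactants: 2 dibenzyl squarate
Product: 4 3-(benzyloxy)-4-methylcyclobut-3-ene-1,2-dione, via lithium alkoxide adduct 3 (not isolated)
Conditions: MeLi, THF, –78 °C; then TFAA, –78 °C → rt; aq. NH4Cl
Reagents that add atoms: methyllithium, [Li]C
Why: 1,2-Addition of the organolithium to one squarate carbonyl, then trifluoroacetylation, ionisation and hydrolytic loss of one benzyloxy group (acid-mediated allylic transposition), is the standard entry to 3-alkoxy-4-alkylcyclobutenediones.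

Step 3
Reactants: 5 3,3-diethoxyprop-1-yne
Product: 7 tert-butyl 4,4-diethoxybut-2-ynoate, via lithium acetylide 6 (not isolated)
Conditions: n-BuLi, THF, –78 °C; then Boc2O, –78 → 0 °C
Reagents that add atoms: di-tert-butyl dicarbonate, CC(C)(C)OC(=O)OC(=O)OC(C)(C)C
Why: C-Acylation of a lithium acetylide with the dicarbonate should give the tert-butyl ynoate directly, the bulky ester being wanted for the organomagnesium step.

Step 4
Reactants: 7 tert-butyl 4,4-diethoxybut-2-ynoate
Product: 8 tert-butyl (E)-4,4-diethoxy-3-(trimethylstannyl)but-2-enoate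
Conditions: Me6Sn2, MeLi, THF, –20 °C; CuBr·SMe2, –78 °C; then 7, MeOH, –78 °C
Reagents that add atoms: hexamethylditin, C[Sn](C)(C)[Sn](C)(C)C
Why: syn-Stannylcupration of the α,β-acetylenic ester under kinetic control (protonation at –78 °C) should put tin on the β-carbon and hydrogen cis to it, giving the E-stannane with acetal and ester cis.

Step 5
Reactants: 8 tert-butyl (E)-4,4-diethoxy-3-(trimethylstannyl)but-2-enoate
Product: 9 tert-butyl (E)-4,4-diethoxy-3-iodobut-2-enoate
Conditions: I2, CH2Cl2, 0 °C
Reagents that add atoms: iodine, II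
Why: Iododestannylation of an alkenylstannane is an ipso electrophilic substitution that proceeds with retention of double-bond geometry.

Step 6
Reactants: 9 tert-butyl (E)-4,4-diethoxy-3-iodobut-2-enoate; 4 3-(benzyloxy)-4-methylcyclobut-3-ene-1,2-dione
Product: 11 racemic tert-butyl (Z)-3-[2-(benzyloxy)-1-hydroxy-3-methyl-4-oxocyclobut-2-en-1-yl]-4,4-diethoxybut-2-enoate, via alkenylmagnesium chloride 10 (not isolated)
Conditions: i-PrMgCl·LiCl, THF, –40 °C; then cannulation into 4, THF, –78 °C; aq. NH4Cl
Reagents that add atoms: none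
Why: Iodine–magnesium exchange with the turbo-Grignard reagent should outrun attack on the tert-butyl ester at –40 °C, and the alkenylmagnesium should add 1,2 to the ketone-like carbonyl next to the benzyloxy carbon (the other carbonyl is a vinylogous ester); the carbinol centre is racemic and is erased in step 7.

Step 7
Reactants: 11 racemic tert-butyl (Z)-3-[2-(benzyloxy)-1-hydroxy-3-methyl-4-oxocyclobut-2-en-1-yl]-4,4-diethoxybut-2-enoate
Product: 14 tert-butyl 4-(benzyloxy)-2-(diethoxymethyl)-3,6-dihydroxy-5-methylbenzoate, via hydroxy dienylketene 12 (not isolated), via cyclohexadienone tautomer 13 (not isolated)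
Conditions: toluene (degassed, dilute), 110 °C, Ar
Reagents that add atoms: none
Why: Heating triggers conrotatory 4π opening of the cyclobutenone (cleavage of the carbonyl–carbinol bond) to the hydroxy dienylketene 12; a 6π electrocyclisation then joins the ketene carbon to the ester-bearing alkene carbon and closes ring B as cyclohexadienone 13, whose enolisation gives the aromatic hydroquinone 14. The closest known reaction is the Moore rearrangement of 4-alkenyl- and 4-aryl-4-hydroxycyclobutenones to hydroquinones. Ring B closes in a six-electron electrocyclic mode; the only sp3 carbon formed (in 13) is lost on tautomerisation, so no stereocentre remains. The step needs torquoselective opening with hydroxyl outward and alkenyl inward, which the donor hydroxyl secures, and the E-disposed ester (hydrogen on the inside of the triene) keeps the closure unhindered and rules out lactonisation. The substitution pattern is fixed by the regioselective addition in step 6, and the two phenols of 14 differ (one hydrogen-bonded to the ester, one free), which step 11 uses.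

Step 8
Reactants: 15 3-fluoro-5-methylanisole
Product: 17 2-fluoro-6-methoxy-4-methylbenzaldehyde, via aryllithium 16 (not isolated)
Conditions: n-BuLi, THF, –78 °C; then DMF; aq. HCl
Reagents that add atoms: N,N-dimethylformamide, CN(C)C=O
Why: Directed ortho-metalation should occur at the position flanked by fluorine and methoxy, where both groups direct, and the aryllithium is formylated by DMF.

Step 9
Reactants: 17 2-fluoro-6-methoxy-4-methylbenzaldehyde
Product: 18 3-bromo-2-fluoro-6-methoxy-4-methylbenzaldehyde
Conditions: Br2, NaOAc, AcOH, rt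
Reagents that add atoms: bromine, BrBr
Why: Electrophilic aromatic bromination should go para to the methoxy group (also ortho to fluorine and methyl, meta to the aldehyde), the only other free position being the more crowded one ortho to methoxy.

Step 10
Reactants: 18 3-bromo-2-fluoro-6-methoxy-4-methylbenzaldehyde
Product: 19 benzyl 2-fluoro-3-formyl-4-methoxy-6-methylbenzoate
Conditions: Pd(OAc)2 (cat.), Xantphos, CO (1 atm), BnOH, Et3N, toluene, 80 °C
Reagents that add atoms: carbon monoxide, [C-]#[O+]; benzyl alcohol, OCc1ccccc1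
Why: Palladium-catalysed alkoxycarbonylation of the aryl bromide (Heck carbonylation) with a wide-bite-angle diphosphine is established for ortho-substituted bromides at atmospheric pressure and should leave aldehyde and fluoride untouched.

Step 11
Reactants: 14 tert-butyl 4-(benzyloxy)-2-(diethoxymethyl)-3,6-dihydroxy-5-methylbenzoate; 19 benzyl 2-fluoro-3-formyl-4-methoxy-6-methylbenzoate
Product: 20 tert-butyl 4-(benzyloxy)-3-{2-[(benzyloxy)carbonyl]-6-formyl-5-methoxy-3-methylphenoxy}-2-(diethoxymethyl)-6-hydroxy-5-methylbenzoate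
Conditions: K2CO3, DMF (degassed), 60 °C, Ar
Reagents that add atoms: none
Why: Nucleophilic aromatic substitution (SNAr) of a fluoride activated by an ortho formyl and an ortho ester group should occur at the free phenol of 14, because the other phenol is hydrogen-bonded to the ester carbonyl and is the less nucleophilic site, as in the selective O-alkylation of 2,5-dihydroxybenzoates.

Step 12
Reactants: 20 tert-butyl 4-(benzyloxy)-3-{2-[(benzyloxy)carbonyl]-6-formyl-5-methoxy-3-methylphenoxy}-2-(diethoxymethyl)-6-hydroxy-5-methylbenzoate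
Product: 21 2-[3-(tert-butoxycarbonyl)-2-(diethoxymethyl)-4,6-dihydroxy-5-methylphenoxy]-3-formyl-4-methoxy-6-methylbenzoic acid
Conditions: H2 (1 atm), 10% Pd/C, EtOAc, rt, stopped after uptake of 2 equiv H2
Reagents that add atoms: none
Why: Hydrogenolysis of the benzyl ester and the aryl benzyl ether is fast on Pd/C, whereas the doubly ortho-substituted aryl aldehyde, the acetal and the tert-butyl ester should survive in a neutral aprotic solvent.

Step 13
Reactants: 21 2-[3-(tert-butoxycarbonyl)-2-(diethoxymethyl)-4,6-dihydroxy-5-methylphenoxy]-3-formyl-4-methoxy-6-methylbenzoic acid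
Product: 22 tert-butyl 6-(diethoxymethyl)-4-formyl-8-hydroxy-3-methoxy-1,9-dimethyl-11-oxo-11H-dibenzo[b,e][1,4]dioxepine-7-carboxylate
Conditions: DCC, CH2Cl2 (high dilution), 0 °C → rt
Reagents that add atoms: none
Why: Carbodiimide-mediated lactonisation should close the seven-membered depsidone ring onto the phenol ortho to the ether bridge, the only hydroxyl within reach of the activated acid.

Step 14
Reactants: 22 tert-butyl 6-(diethoxymethyl)-4-formyl-8-hydroxy-3-methoxy-1,9-dimethyl-11-oxo-11H-dibenzo[b,e][1,4]dioxepine-7-carboxylate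
Product: 23 racemic stictic acid
Conditions: TFA/CH2Cl2/H2O (10:10:1), 0 °C → rt
Reagents that add atoms: water, O
Why: Acidolysis of the tert-butyl ester and hydrolysis of the diethyl acetal give a 2-formylbenzoic acid that closes to its ring tautomer, the 3-hydroxyphthalide (racemic), while the aryl ester of the depsidone is stable to acid.

Step 15
Reactants: 23 racemic stictic acid
Product: 24 (R)-O-isobutyrylstictic acid
Conditions: BTM (benzotetramisole, 10 mol%, enantiomer chosen for the required configuration of 24), (i-PrCO)2O (1.2 equiv), i-Pr2NEt (1 equiv), THF, 0 °C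
Reagents that add atoms: isobutyric anhydride, CC(C)C(=O)OC(=O)C(C)C
Why: In this acylative dynamic kinetic resolution the lactol epimers interconvert through the open aldehyde–carboxylate under the amine base while the chiral acyl isothiouronium ion acylates one of them faster, so the catalyst sets the R configuration; the chelated, doubly flanked phenol should react far more slowly.

Step 16
Reactants: 24 (R)-O-isobutyrylstictic acid
Product: 25 (R)-O-isobutyrylcryptostictic acid
Conditions: NaBH(OAc)3 (3 equiv), AcOH (cat.), THF, 0 °C → rt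
Reagents that add atoms: none
Why: Triacetoxyborohydride is a weak hydride donor that reduces aldehydes chemoselectively under mildly acidic conditions and should leave both lactones, the lactol ester and its stereocentre untouched.

Step 17
Reactants: 25 (R)-O-isobutyrylcryptostictic acid
Product: 26 (R)-cryptostictic acid
Conditions: Novozym 435 (immobilised Candida antarctica lipase B), n-BuOH, THF/MTBE, 20 °C; filtration, evaporation below rt
Reagents that add atoms: none
Why: Lipase-catalysed alcoholysis cleaves the acyl–oxygen bond of the activated lactol ester under neutral, water-free conditions, so no bond at the stereocentre is broken and ring opening of the lactol is not promoted.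

**Compound list**

1 | squaric acid (3,4-dihydroxycyclobut-3-ene-1,2-dione) | O=C1C(=O)C(O)=C1O | starting material
2 | dibenzyl squarate (3,4-bis(benzyloxy)cyclobut-3-ene-1,2-dione) | O=C1C(=O)C(OCc2ccccc2)=C1OCc1ccccc1 | intermediate
3 | lithium 2,3-bis(benzyloxy)-1-methyl-4-oxocyclobut-2-en-1-olate (racemic) | CC1([O-])C(OCc2ccccc2)=C(OCc2ccccc2)C1=O.[Li+] | intermediate
4 | 3-(benzyloxy)-4-methylcyclobut-3-ene-1,2-dione | CC1=C(OCc2ccccc2)C(=O)C1=O | intermediate
5 | 3,3-diethoxyprop-1-yne | CCOC(OCC)C#C | starting material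
6 | (3,3-diethoxyprop-1-yn-1-yl)lithium | CCOC(OCC)C#C[Li] | intermediate
7 | tert-butyl 4,4-diethoxybut-2-ynoate | CCOC(OCC)C#CC(=O)OC(C)(C)C | intermediate
8 | tert-butyl (E)-4,4-diethoxy-3-(trimethylstannyl)but-2-enoate | C[Sn](C)(C)/C(C(OCC)OCC)=C/C(=O)OC(C)(C)C | intermediate
9 | tert-butyl (E)-4,4-diethoxy-3-iodobut-2-enoate | I/C(C(OCC)OCC)=C/C(=O)OC(C)(C)C | intermediate
10 | [(E)-4-tert-butoxy-1,1-diethoxy-4-oxobut-2-en-2-yl]magnesium chloride | Cl[Mg]/C(C(OCC)OCC)=C/C(=O)OC(C)(C)C | intermediate
11 | tert-butyl (Z)-3-[2-(benzyloxy)-1-hydroxy-3-methyl-4-oxocyclobut-2-en-1-yl]-4,4-diethoxybut-2-enoate (racemic) | CC1=C(OCc2ccccc2)C(O)(/C(C(OCC)OCC)=C/C(=O)OC(C)(C)C)C1=O | intermediate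
12 | tert-butyl (2Z,4Z)-5-(benzyloxy)-3-(diethoxymethyl)-4-hydroxy-6-methyl-7-oxohepta-2,4,6-trienoate (hydroxy dienylketene) | O=C=C(C)/C(OCc1ccccc1)=C(/O)\C(C(OCC)OCC)=C\C(=O)OC(C)(C)C | intermediate
13 | tert-butyl 4-(benzyloxy)-2-(diethoxymethyl)-3-hydroxy-5-methyl-6-oxocyclohexa-2,4-diene-1-carboxylate (racemic) | CC1=C(OCc2ccccc2)C(O)=C(C(OCC)OCC)C(C(=O)OC(C)(C)C)C1=O | intermediate
14 | tert-butyl 4-(benzyloxy)-2-(diethoxymethyl)-3,6-dihydroxy-5-methylbenzoate | Cc1c(O)c(C(=O)OC(C)(C)C)c(C(OCC)OCC)c(O)c1OCc1ccccc1 | intermediate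
15 | 3-fluoro-5-methylanisole (1-fluoro-3-methoxy-5-methylbenzene) | COc1cc(C)cc(F)c1 | starting material
16 | (2-fluoro-6-methoxy-4-methylphenyl)lithium | COc1cc(C)cc(F)c1[Li] | intermediate
17 | 2-fluoro-6-methoxy-4-methylbenzaldehyde | COc1cc(C)cc(F)c1C=O | intermediate
18 | 3-bromo-2-fluoro-6-methoxy-4-methylbenzaldehyde | COc1cc(C)c(Br)c(F)c1C=O | intermediate
19 | benzyl 2-fluoro-3-formyl-4-methoxy-6-methylbenzoate | COc1cc(C)c(C(=O)OCc2ccccc2)c(F)c1C=O | intermediate
20 | tert-butyl 4-(benzyloxy)-3-{2-[(benzyloxy)carbonyl]-6-formyl-5-methoxy-3-methylphenoxy}-2-(diethoxymethyl)-6-hydroxy-5-methylbenzoate | COc1cc(C)c(C(=O)OCc2ccccc2)c(Oc2c(OCc3ccccc3)c(C)c(O)c(C(=O)OC(C)(C)C)c2C(OCC)OCC)c1C=O | intermediate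
21 | 2-[3-(tert-butoxycarbonyl)-2-(diethoxymethyl)-4,6-dihydroxy-5-methylphenoxy]-3-formyl-4-methoxy-6-methylbenzoic acid | COc1cc(C)c(C(=O)O)c(Oc2c(O)c(C)c(O)c(C(=O)OC(C)(C)C)c2C(OCC)OCC)c1C=O | intermediate
22 | tert-butyl 6-(diethoxymethyl)-4-formyl-8-hydroxy-3-methoxy-1,9-dimethyl-11-oxo-11H-dibenzo[b,e][1,4]dioxepine-7-carboxylate | COc1cc(C)c2c(c1C=O)Oc1c(c(C)c(O)c(C(=O)OC(C)(C)C)c1C(OCC)OCC)OC2=O | intermediate
23 | racemic stictic acid (rac-1,4-dihydroxy-10-methoxy-5,8-dimethyl-3,7-dioxo-1,3-dihydro-7H-isobenzofuro[4,5-b][1,4]benzodioxepine-11-carbaldehyde) | COc1cc(C)c2c(c1C=O)Oc1c(c(C)c(O)c3c1C(O)OC3=O)OC2=O | intermediate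
24 | (R)-O-isobutyrylstictic acid ((1R)-11-formyl-4-hydroxy-10-methoxy-5,8-dimethyl-3,7-dioxo-1,3-dihydro-7H-isobenzofuro[4,5-b][1,4]benzodioxepin-1-yl 2-methylpropanoate) | COc1cc(C)c2c(c1C=O)Oc1c(c(C)c(O)c3c1[C@H](OC(=O)C(C)C)OC3=O)OC2=O | intermediate
25 | (R)-O-isobutyrylcryptostictic acid ((1R)-4-hydroxy-11-(hydroxymethyl)-10-methoxy-5,8-dimethyl-3,7-dioxo-1,3-dihydro-7H-isobenzofuro[4,5-b][1,4]benzodioxepin-1-yl 2-methylpropanoate) | COc1cc(C)c2c(c1CO)Oc1c(c(C)c(O)c3c1[C@H](OC(=O)C(C)C)OC3=O)OC2=O | intermediate
26 | (R)-cryptostictic acid, CNP0367167.1 ((1R)-1,4-dihydroxy-11-(hydroxymethyl)-10-methoxy-5,8-dimethyl-1H,7H-isobenzofuro[4,5-b][1,4]benzodioxepine-3,7-dione) | COc1cc(C)c2c(c1CO)Oc1c(c(C)c(O)c3c1[C@H](O)OC3=O)OC2=O | target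

**Count and risks**

Total step count: 17. Longest linear sequence: 12 steps (steps 3–7 and 11–17, from 3,3-diethoxyprop-1-yne).

Steps most likely to fail:

Step 6. The alkenylmagnesium may be consumed by its own ester, the isopropyl reagent may add to the β-iodo enoate with loss of iodide, or the E geometry may be lost before addition. The fallback carries the carboxyl carbon as a hindered tertiary amide, which tolerates an alkenyllithium. It sets out from 5 and comes back at 23.
- The lithium acetylide of 5 is acylated with diisopropylcarbamoyl chloride to 4,4-diethoxy-N,N-diisopropylbut-2-ynamide F1.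
- Stannylcupration as in step 4 should give (E)-4,4-diethoxy-N,N-diisopropyl-3-(trimethylstannyl)but-2-enamide F2.
- Tin–lithium exchange (MeLi, THF, –78 °C) and addition to 4 give the cyclobutenone amide adduct F3, and thermolysis as in step 7 gives the hydroquinone amide F4.
- SNAr with 19, hydrogenolysis and DCC lactonisation as in steps 11–13 lead through the diaryl ether amide F5 and the seco acid amide F6 to the depsidone amide F7.
- Aqueous acid (TFA/H2O, 40 °C) then hydrolyses the acetal and, assisted by the neighbouring oxocarbenium ion, the amide, delivering 23.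

Step 11. Arylation may occur at the chelated phenol or at both phenols, and the electron-rich phenoxide may be oxidised by air. The fallback makes the site unambiguous by protection. It sets out from 14 and comes back at 21.
- Allyl bromide/K2CO3 (acetone) alkylates only the free phenol to the allyl ether F8.
- NaH/BnBr benzylates the chelated phenol to the allyl benzyl diether F9.
- Pd(PPh3)4/morpholine removes the allyl group to give the mono-phenol F10, in which only the wanted hydroxyl is free.
- SNAr with 19 gives the tribenzyl diaryl ether F11, and the hydrogenolysis of step 12 removes all three benzyl groups to give 21.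

Step 17. Enantiopurity may erode through ring–chain tautomerism of the freed lactol, or turnover may be slow if the R ester is the antipode the enzyme handles poorly. The fallback replaces asymmetric acylation and enzymatic release by a physical resolution. It sets out from 23 and comes back at 26.
- 23 is reduced with NaBH(OAc)3 as in step 16 to racemic cryptostictic acid F12.
- The enantiomers are separated by preparative chiral SFC (immobilised polysaccharide phase, CO2/MeCN, ≤10 °C) to give 26; the unwanted enantiomer can be racemised with a trace of base and recycled.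

**Further compounds**

F1 | step 6 | 4,4-diethoxy-N,N-diisopropylbut-2-ynamide | CCOC(OCC)C#CC(=O)N(C(C)C)C(C)C
F2 | step 6 | (E)-4,4-diethoxy-N,N-diisopropyl-3-(trimethylstannyl)but-2-enamide | C[Sn](C)(C)/C(C(OCC)OCC)=C/C(=O)N(C(C)C)C(C)C
F3 | step 6 | (Z)-3-[2-(benzyloxy)-1-hydroxy-3-methyl-4-oxocyclobut-2-en-1-yl]-4,4-diethoxy-N,N-diisopropylbut-2-enamide (racemic) | CC1=C(OCc2ccccc2)C(O)(/C(C(OCC)OCC)=C/C(=O)N(C(C)C)C(C)C)C1=O
F4 | step 6 | 4-(benzyloxy)-2-(diethoxymethyl)-3,6-dihydroxy-N,N-diisopropyl-5-methylbenzamide | Cc1c(O)c(C(=O)N(C(C)C)C(C)C)c(C(OCC)OCC)c(O)c1OCc1ccccc1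
F5 | step 6 | benzyl 2-[6-(benzyloxy)-2-(diethoxymethyl)-3-(diisopropylcarbamoyl)-4-hydroxy-5-methylphenoxy]-3-formyl-4-methoxy-6-methylbenzoate | COc1cc(C)c(C(=O)OCc2ccccc2)c(Oc2c(OCc3ccccc3)c(C)c(O)c(C(=O)N(C(C)C)C(C)C)c2C(OCC)OCC)c1C=O
F6 | step 6 | 2-[2-(diethoxymethyl)-3-(diisopropylcarbamoyl)-4,6-dihydroxy-5-methylphenoxy]-3-formyl-4-methoxy-6-methylbenzoic acid | COc1cc(C)c(C(=O)O)c(Oc2c(O)c(C)c(O)c(C(=O)N(C(C)C)C(C)C)c2C(OCC)OCC)c1C=O
F7 | step 6 | 6-(diethoxymethyl)-4-formyl-8-hydroxy-3-methoxy-1,9-dimethyl-11-oxo-N,N-diisopropyl-11H-dibenzo[b,e][1,4]dioxepine-7-carboxamide | COc1cc(C)c2c(c1C=O)Oc1c(c(C)c(O)c(C(=O)N(C(C)C)C(C)C)c1C(OCC)OCC)OC2=O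
F8 | step 11 | tert-butyl 3-(allyloxy)-4-(benzyloxy)-2-(diethoxymethyl)-6-hydroxy-5-methylbenzoate | CCOC(OCC)c1c(OCC=C)c(OCc2ccccc2)c(C)c(O)c1C(=O)OC(C)(C)C
F9 | step 11 | tert-butyl 3-(allyloxy)-4,6-bis(benzyloxy)-2-(diethoxymethyl)-5-methylbenzoate | CCOC(OCC)c1c(OCC=C)c(OCc2ccccc2)c(C)c(OCc2ccccc2)c1C(=O)OC(C)(C)C
F10 | step 11 | tert-butyl 4,6-bis(benzyloxy)-2-(diethoxymethyl)-3-hydroxy-5-methylbenzoate | CCOC(OCC)c1c(O)c(OCc2ccccc2)c(C)c(OCc2ccccc2)c1C(=O)OC(C)(C)C
F11 | step 11 | tert-butyl 4,6-bis(benzyloxy)-3-{2-[(benzyloxy)carbonyl]-6-formyl-5-methoxy-3-methylphenoxy}-2-(diethoxymethyl)-5-methylbenzoate | COc1cc(C)c(C(=O)OCc2ccccc2)c(Oc2c(OCc3ccccc3)c(C)c(OCc3ccccc3)c(C(=O)OC(C)(C)C)c2C(OCC)OCC)c1C=O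
F12 | step 17 | racemic cryptostictic acid | COc1cc(C)c2c(c1CO)Oc1c(c(C)c(O)c3c1C(O)OC3=O)OC2=O
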